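**Retrosynthetic overview**
1. Target 13 ⇒ its octa-O-benzyl ether 12; one neutral hydrogenolysis is the last step.
2. Flavanone ring C of 12 (last ring formed; C2 set here) ⇒ alkylidene β-keto ester 10 by enantioselective oxa-Michael closure and decarboxylation ⇒ biaryl aldehyde 6 + β-keto ester 9 (from phloroacetophenone 7).
3. Key disconnection, the 2'–8'' biaryl bond of 6 ⇒ phenol 3, oxidised to the o-quinone monoketal 4 so that its normally nucleophilic ring carbon becomes an electrophile (a phenol-derived enolonium equivalent), + the innately nucleophilic C8 of tetra-O-benzylluteolin 2.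
4. Ring order: the three flavone rings are bought intact as luteolin 1; the biaryl bond comes first, flavanone ring C last.

Assumption: the SMILES fixes only C2 (S) and not the sense of the hindered 2'–8'' axis, so the axis is left uncontrolled (atropisomers, if stable, are separated by HPLC at 12 or 13); 3 is taken as a catalogue building block.

Abbreviation used in names: FL = 5,7-bis(benzyloxy)-2-[3,4-bis(benzyloxy)phenyl]-4-oxo-4H-chromen-8-yl (the tetra-O-benzylluteolin-8-yl group).

**Route**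

Step 1
Reactants: 1 luteolin
Product: 2 5,7-bis(benzyloxy)-2-[3,4-bis(benzyloxy)phenyl]-4H-chromen-4-one
Conditions: BnBr (6 equiv), K2CO3 (8 equiv), DMF, 80 °C
Reagents that add atoms: benzyl bromide, BrCc1ccccc1
Why: Exhaustive Williamson etherification (the chelated 5-OH reacts last and needs excess halide and heat), giving a soluble 5,7-dialkoxyflavone whose C8, between O1 and 7-OBn, is the most accessible nucleophilic carbon of ring A.

Step 2
Reactants: 3 3-(benzyloxy)-4-hydroxybenzaldehyde (1.5 equiv); 2 5,7-bis(benzyloxy)-2-[3,4-bis(benzyloxy)phenyl]-4H-chromen-4-one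
Product: 5 3-(benzyloxy)-2-FL-4-hydroxybenzaldehyde, via masked o-benzoquinone 4 (not isolated)
Conditions: PhI(OAc)2 (1.0 equiv to 3), BnOH (5 equiv), CH2Cl2, 0 °C; then 2, BF3·OEt2, −40 to 0 °C
Reagents that add atoms: benzyl alcohol, OCc1ccccc1 (second benzyloxy group of the ketal in 4; one equivalent is released again on aromatisation)
Why: Proposed new method: oxidative dearomatisation of the 2-alkoxyphenol gives o-quinone monoketal 4, in which ring carbon C2 (normally nucleophilic) is both the terminus of the dienone and the β-carbon of the enal, so Lewis-acid-promoted Friedel–Crafts-type conjugate addition of C8 of 2 (C6 is flanked by two benzyloxy groups) followed by loss of BnOH from the adjacent ketal carbon rearomatises to the 2-aryl-3-alkoxy-4-hydroxybenzaldehyde, the hindered axis being made through an sp3 carbon; the closest known reaction type is the acid-mediated Michael addition–aromatisation of electron-rich arenes and indoles to masked o-benzoquinones bearing an acceptor para to the ring carbonyl, which gives this same substitution pattern, the new elements being the weaker flavone ring-A nucleophile and the fourfold ortho-substituted biaryl.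

Step 3
Reactants: 5 3-(benzyloxy)-2-FL-4-hydroxybenzaldehyde
Product: 6 3,4-bis(benzyloxy)-2-FL-benzaldehyde
Conditions: BnBr, K2CO3, DMF, rt
Reagents that add atoms: benzyl bromide, BrCc1ccccc1
Why: Williamson etherification of the acidic phenol para to the formyl group, which must be capped so that the aldehyde stays electrophilic and no extra phenoxide interferes with the amine-catalysed steps.

Step 4
Reactants: 7 1-(2,4,6-trihydroxyphenyl)ethan-1-one (phloroacetophenone)
Product: 8 1-[2,4-bis(benzyloxy)-6-hydroxyphenyl]ethan-1-one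
Conditions: BnBr (2.05 equiv), K2CO3, DMF, 0 °C to rt
Reagents that add atoms: benzyl bromide, BrCc1ccccc1
Why: Selective Williamson etherification, the hydroxyl that stays hydrogen-bonded to the acetyl group being the least reactive and remaining free.

Step 5
Reactants: 8 1-[2,4-bis(benzyloxy)-6-hydroxyphenyl]ethan-1-one
Product: 9 tert-butyl 3-[2,4-bis(benzyloxy)-6-hydroxyphenyl]-3-oxopropanoate
Conditions: LiN(SiMe3)2 (3.2 equiv), THF, −78 °C; Boc2O (1.1 equiv), −78 to −20 °C; AcOH
Reagents that add atoms: di-tert-butyl dicarbonate, CC(C)(C)OC(=O)OC(=O)OC(C)(C)C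
Why: Claisen-type C-acylation of the phenoxide/enolate dianion, any aryl tert-butyl carbonate formed first being funnelled to the same β-keto ester by Baker–Venkataraman-type O-to-C acyl transfer while the third equivalent of base holds the product as its enolate.

Step 6
Reactants: 6 3,4-bis(benzyloxy)-2-FL-benzaldehyde; 9 tert-butyl 3-[2,4-bis(benzyloxy)-6-hydroxyphenyl]-3-oxopropanoate (1.3 equiv)
Product: 10 tert-butyl 2-[2,4-bis(benzyloxy)-6-hydroxybenzoyl]-3-[3,4-bis(benzyloxy)-2-FL-phenyl]prop-2-enoate (E/Z mixture used as such)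
Conditions: piperidine (20 mol %), AcOH (20 mol %), toluene, 4 Å MS, 60 °C
Reagents that add atoms: none
Why: Knoevenagel condensation of the non-enolisable aldehyde with the β-keto ester under buffered amine/acid catalysis, which spares the flavone and leaves the hydrogen-bonded 2-OH uncyclised.

Step 7
Reactants: 10 tert-butyl 2-[2,4-bis(benzyloxy)-6-hydroxybenzoyl]-3-[3,4-bis(benzyloxy)-2-FL-phenyl]prop-2-enoate
Product: 12 (2S)-5,7-bis(benzyloxy)-2-[3,4-bis(benzyloxy)-2-FL-phenyl]chroman-4-one, via tert-butyl flavanone-3-carboxylate 11 (not isolated)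
Conditions: epi-aminoquinidine-derived 3,5-(CF3)2C6H3 thiourea (10 mol %), toluene, −25 °C; then TsOH·H2O (0.5 equiv), 80 °C
Reagents that add atoms: none
Why: Enantioselective intramolecular oxa-Michael addition under bifunctional Cinchona thiourea catalysis (the thiourea binds the β-keto ester and the quinuclidine delivers the phenol to one face of the alkylidene, setting C2 as S; the quinine-derived pseudoenantiomer gives the mirror-image series, so the 2S-selective member of the pair is confirmed by CD in a first run), followed by acid-mediated loss of isobutene and CO2, which removes the activating ester without touching C2.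

Step 8
Reactants: 12 (2S)-5,7-bis(benzyloxy)-2-[3,4-bis(benzyloxy)-2-FL-phenyl]chroman-4-one
Product: 13 (2S)-2-{2-[2-(3,4-dihydroxyphenyl)-5,7-dihydroxy-4-oxo-4H-chromen-8-yl]-3,4-dihydroxyphenyl}-5,7-dihydroxychroman-4-one
Conditions: H2 (1 atm), Pd(OH)2/C, THF/MeOH, rt
Reagents that add atoms: none
Why: Hydrogenolysis of eight benzyl aryl ethers under neutral conditions, which neither opens the flavanone (no base, so C2 stays S) nor reduces the chromone or the aryl ketone at 1 atm.

**Compound list**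
1 | luteolin, 2-(3,4-dihydroxyphenyl)-5,7-dihydroxy-4H-chromen-4-one | O=c1cc(-c2ccc(O)c(O)c2)oc2cc(O)cc(O)c12 | starting material
2 | 5,7-bis(benzyloxy)-2-[3,4-bis(benzyloxy)phenyl]-4H-chromen-4-one (tetra-O-benzylluteolin) | O=c1cc(-c2ccc(OCc3ccccc3)c(OCc3ccccc3)c2)oc2cc(OCc3ccccc3)cc(OCc3ccccc3)c12 | intermediate
3 | 3-(benzyloxy)-4-hydroxybenzaldehyde | O=Cc1ccc(O)c(OCc2ccccc2)c1 | starting material
4 | 3,3-bis(benzyloxy)-4-oxocyclohexa-1,5-diene-1-carbaldehyde (masked o-benzoquinone) | O=CC1=CC(OCc2ccccc2)(OCc2ccccc2)C(=O)C=C1 | intermediate (not isolated)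
5 | 3-(benzyloxy)-2-FL-4-hydroxybenzaldehyde (axis uncontrolled) | O=Cc1ccc(O)c(OCc2ccccc2)c1-c1c(OCc2ccccc2)cc(OCc2ccccc2)c2c(=O)cc(-c3ccc(OCc4ccccc4)c(OCc4ccccc4)c3)oc12 | intermediate
6 | 3,4-bis(benzyloxy)-2-FL-benzaldehyde (axis uncontrolled) | O=Cc1ccc(OCc2ccccc2)c(OCc2ccccc2)c1-c1c(OCc2ccccc2)cc(OCc2ccccc2)c2c(=O)cc(-c3ccc(OCc4ccccc4)c(OCc4ccccc4)c3)oc12 | intermediate
7 | 1-(2,4,6-trihydroxyphenyl)ethan-1-one (phloroacetophenone) | CC(=O)c1c(O)cc(O)cc1O | starting material
8 | 1-[2,4-bis(benzyloxy)-6-hydroxyphenyl]ethan-1-one | CC(=O)c1c(O)cc(OCc2ccccc2)cc1OCc1ccccc1 | intermediate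
9 | tert-butyl 3-[2,4-bis(benzyloxy)-6-hydroxyphenyl]-3-oxopropanoate | CC(C)(C)OC(=O)CC(=O)c1c(O)cc(OCc2ccccc2)cc1OCc1ccccc1 | intermediate
10 | tert-butyl 2-[2,4-bis(benzyloxy)-6-hydroxybenzoyl]-3-[3,4-bis(benzyloxy)-2-FL-phenyl]prop-2-enoate (E/Z mixture) | CC(C)(C)OC(=O)C(=Cc1ccc(OCc2ccccc2)c(OCc2ccccc2)c1-c1c(OCc2ccccc2)cc(OCc2ccccc2)c2c(=O)cc(-c3ccc(OCc4ccccc4)c(OCc4ccccc4)c3)oc12)C(=O)c1c(O)cc(OCc2ccccc2)cc1OCc1ccccc1 | intermediate
11 | tert-butyl (2S)-5,7-bis(benzyloxy)-2-[3,4-bis(benzyloxy)-2-FL-phenyl]-4-oxochromane-3-carboxylate (C3 epimers and enol) | O=C1C(C(=O)OC(C)(C)C)[C@@H](c2ccc(OCc3ccccc3)c(OCc3ccccc3)c2-c2c(OCc3ccccc3)cc(OCc3ccccc3)c3c(=O)cc(-c4ccc(OCc5ccccc5)c(OCc5ccccc5)c4)oc23)Oc2cc(OCc3ccccc3)cc(OCc3ccccc3)c21 | intermediate (not isolated)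
12 | (2S)-5,7-bis(benzyloxy)-2-[3,4-bis(benzyloxy)-2-FL-phenyl]chroman-4-one | O=C1C[C@@H](c2ccc(OCc3ccccc3)c(OCc3ccccc3)c2-c2c(OCc3ccccc3)cc(OCc3ccccc3)c3c(=O)cc(-c4ccc(OCc5ccccc5)c(OCc5ccccc5)c4)oc23)Oc2cc(OCc3ccccc3)cc(OCc3ccccc3)c21 | intermediate
13 | (2S)-2-{2-[2-(3,4-dihydroxyphenyl)-5,7-dihydroxy-4-oxo-4H-chromen-8-yl]-3,4-dihydroxyphenyl}-5,7-dihydroxychroman-4-one (CNP0265600.1) | O=C1C[C@@H](c2ccc(O)c(O)c2-c2c(O)cc(O)c3c(=O)cc(-c4ccc(O)c(O)c4)oc23)Oc2cc(O)cc(O)c21 | target

**Step count**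
Total steps: 8. Longest linear sequence: 6 (steps 1, 2, 3, 6, 7, 8).

**Steps most likely to fail, with fallbacks**

Step 2 (biaryl union). The ring-A nucleophile is weak once BF3 binds the pyrone carbonyl, attack may stray to C6 of 2 or to the 1,4-position of 4, and the fourfold ortho-substituted axis is congested. The fallback sets out from 2 and comes back at 6; it moves the polarity reversal to the flavone. Iodination of 2 at C8 (NIS, CF3CO2H, CH2Cl2) gives 5,7-bis(benzyloxy)-2-[3,4-bis(benzyloxy)phenyl]-8-iodo-4H-chromen-4-one F1. Borylation (Pd(OAc)2, XPhos, B2(OH)4, KOAc, EtOH, 80 °C) gives FL-boronic acid F2. Boron-to-bismuth exchange with the sulfone-bridged trivalent bismuth tosylate (C12H8O2S)Bi(OTs) and oxidation to pentavalent bismuth with mCPBA make the flavonyl group an aryl cation equivalent. Commercial 4-(benzyloxy)-3-hydroxybenzaldehyde is then added and is arylated at its only free ortho carbon, between OH and CHO, giving 4-(benzyloxy)-2-FL-3-hydroxybenzaldehyde F3. Benzylation of F3 (BnBr, K2CO3, DMF) gives 6.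

Step 7 (enantioselective ring closure). The bulky ortho-biaryl group at the β-carbon may erode ee, background closure is racemic, and the uncontrolled axis gives two diastereomers. The fallback sets out from 10 and comes back at 12. Treatment of 10 with TsOH·H2O in toluene at 80 °C gives, by uncatalysed oxa-Michael addition and decarboxylation, rac-5,7-bis(benzyloxy)-2-[3,4-bis(benzyloxy)-2-FL-phenyl]chroman-4-one F5. Kinetic resolution by asymmetric transfer hydrogenation with RuCl[(R,R)-TsDPEN](p-cymene) and HCO2H/Et3N reduces the 2R ketone (hydride anti to the 2-aryl group) to (2R,4R)-5,7-bis(benzyloxy)-2-[3,4-bis(benzyloxy)-2-FL-phenyl]chroman-4-ol F6. Unreacted (2S)-ketone is recovered (at most 50 %) as 12.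

Step 6 (Knoevenagel condensation). The hindered, electron-rich aldehyde may condense slowly, and piperidine may trigger premature racemic closure. The fallback sets out from 6 (with 8) and comes back at 12. Claisen–Schmidt condensation of 6 with 8 (KOH, EtOH/THF, rt) gives (E)-1-[2,4-bis(benzyloxy)-6-hydroxyphenyl]-3-[3,4-bis(benzyloxy)-2-FL-phenyl]prop-2-en-1-one F4. Direct enantioselective oxa-Michael cyclisation of this unactivated chalcone with a Cinchona-derived bifunctional squaramide (toluene, 0 °C) gives 12, at a lower ee that is raised by chromatography on a chiral phase.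

**Further compounds**
F1 | step 2 | 5,7-bis(benzyloxy)-2-[3,4-bis(benzyloxy)phenyl]-8-iodo-4H-chromen-4-one | O=c1cc(-c2ccc(OCc3ccccc3)c(OCc3ccccc3)c2)oc2c(I)c(OCc3ccccc3)cc(OCc3ccccc3)c12
F2 | step 2 | {5,7-bis(benzyloxy)-2-[3,4-bis(benzyloxy)phenyl]-4-oxo-4H-chromen-8-yl}boronic acid | O=c1cc(-c2ccc(OCc3ccccc3)c(OCc3ccccc3)c2)oc2c(B(O)O)c(OCc3ccccc3)cc(OCc3ccccc3)c12
F3 | step 2 | 4-(benzyloxy)-2-FL-3-hydroxybenzaldehyde | O=Cc1ccc(OCc2ccccc2)c(O)c1-c1c(OCc2ccccc2)cc(OCc2ccccc2)c2c(=O)cc(-c3ccc(OCc4ccccc4)c(OCc4ccccc4)c3)oc12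
F4 | step 6 | (E)-1-[2,4-bis(benzyloxy)-6-hydroxyphenyl]-3-[3,4-bis(benzyloxy)-2-FL-phenyl]prop-2-en-1-one | O=C(/C=C/c1ccc(OCc2ccccc2)c(OCc2ccccc2)c1-c1c(OCc2ccccc2)cc(OCc2ccccc2)c2c(=O)cc(-c3ccc(OCc4ccccc4)c(OCc4ccccc4)c3)oc12)c1c(O)cc(OCc2ccccc2)cc1OCc1ccccc1
F5 | step 7 | rac-5,7-bis(benzyloxy)-2-[3,4-bis(benzyloxy)-2-FL-phenyl]chroman-4-one | O=C1CC(c2ccc(OCc3ccccc3)c(OCc3ccccc3)c2-c2c(OCc3ccccc3)cc(OCc3ccccc3)c3c(=O)cc(-c4ccc(OCc5ccccc5)c(OCc5ccccc5)c4)oc23)Oc2cc(OCc3ccccc3)cc(OCc3ccccc3)c21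
F6 | step 7 | (2R,4R)-5,7-bis(benzyloxy)-2-[3,4-bis(benzyloxy)-2-FL-phenyl]chroman-4-ol | O[C@@H]1C[C@H](c2ccc(OCc3ccccc3)c(OCc3ccccc3)c2-c2c(OCc3ccccc3)cc(OCc3ccccc3)c3c(=O)cc(-c4ccc(OCc5ccccc5)c(OCc5ccccc5)c4)oc23)Oc2cc(OCc3ccccc3)cc(OCc3ccccc3)c21
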